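**Plan**

1. Cuts, last to first: C6–H (hydride onto a 5,6-dione), C3=C4 (dehydrogenation), C4–CH3 (β-keto ester alkylation), C10–isopropyl (1,2-addition), C2–O/C1–H (hydroboration), then the ring bonds C6–C7 and C3–C4.
2. Enabling feature: in the seven-membered ring, C4–C5–C6 is a three-carbon piece oxygenated at its middle carbon and C3–C2–C1–C7 a four-carbon piece ending in two cyclopentane atoms. This is a 2-siloxyvinyl carbenoid plus a 2-vinylcyclopentene.
3. Forward order: the cyclopentene is made first (as its dioxolane, then vinylated). The seven-membered ring is closed onto it by rhodium cyclopropanation and Cope rearrangement. Everything after that is functional-group work on the bicycle.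
4. Stereochemistry: C7 comes from the chiral rhodium catalyst through the cyclopropane. C1/C2, C10 and C6 are each set by reagent approach anti to the angular C7 methyl (hydroboration, organocerium addition, borohydride reduction).
5. Spectator groups: the C10 carbonyl is carried through the key step as a dioxolane and the ester is benzyl. This keeps the diene electron-rich, allows the hydroboration, and lets the ester leave by hydrogenolysis.

Key step: step 6

Locants and faces: C1 ring-fusion CH, C2 anisoyloxy carbon, C3=C4 (methyl on C4), C5 ketone, C6 carbinol, C7 quaternary methyl carbon, C8/C9 methylenes, C10 isopropyl carbinol. β is the face of the C7 methyl. In these locants the target is (1S,2S,6R,7S,10R).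

Assumption: Rh2(S-PTAD)4 is taken to give the (1R,2S)-cyclopropane 9, following its usual sense with donor/acceptor carbenoids; if the sense is opposite, Rh2(R-PTAD)4 is used.

**Route**

Step 1
Reactants: 1 3-methylcyclopent-2-en-1-one
Product: 2 2-iodo-3-methylcyclopent-2-en-1-one
Conditions: I2, pyridine, DMAP (cat.), CH2Cl2, 0 °C → rt
Reagents that add atoms: iodine, II
Why: α-Iodination of an enone by the addition–elimination (Baylis–Hillman-type) mechanism: pyridine adds 1,4, the enolate is iodinated and pyridine is expelled, so iodine can only end up on C2 of the enone.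

Step 2
Reactants: 2 2-iodo-3-methylcyclopent-2-en-1-one
Product: 3 6-iodo-7-methyl-1,4-dioxaspiro[4.4]non-6-ene
Conditions: (TMSOCH2)2, TMSOTf (cat.), CH2Cl2, −78 → 0 °C; pyridine quench
Reagents that add atoms: 1,2-bis(trimethylsilyloxy)ethane, C[Si](C)(C)OCCO[Si](C)(C)C
Why: Silyl-triflate-catalysed acetalisation with the bis-silyl ether of the diol runs under aprotic, non-equilibrating conditions, so the tetrasubstituted C=C should not migrate; the dioxolane removes the Lewis-basic, electron-withdrawing carbonyl from the later diene and makes the two faces at C10 equivalent.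

Step 3
Reactants: 3 6-iodo-7-methyl-1,4-dioxaspiro[4.4]non-6-ene; 4 potassium vinyltrifluoroborate
Product: 5 7-methyl-6-vinyl-1,4-dioxaspiro[4.4]non-6-ene
Conditions: PdCl2(dppf) (cat.), Cs2CO3, THF/H2O (9:1), 70 °C
Reagents that add atoms: none
Why: Suzuki–Miyaura coupling of an alkenyl iodide with a vinyltrifluoroborate; the basic aqueous medium leaves the ketal untouched.

Step 4
Reactants: 6 benzyl acetoacetate
Product: 7 benzyl 2-diazo-3-oxobutanoate
Conditions: 4-acetamidobenzenesulfonyl azide, Et3N, MeCN, 0 °C → rt
Reagents that add atoms: 4-acetamidobenzenesulfonyl azide, CC(=O)Nc1ccc(cc1)S(=O)(=O)N=[N+]=[N-]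
Why: Regitz diazo transfer to the activated methylene of a β-keto ester.

Step 5
Reactants: 7 benzyl 2-diazo-3-oxobutanoate
Product: 8 benzyl 2-diazo-3-(tert-butyldimethylsilyloxy)but-3-enoate
Conditions: TBSOTf, Et3N, CH2Cl2, 0 °C
Reagents that add atoms: tert-butyldimethylsilyl triflate, CC(C)(C)[Si](C)(C)OS(=O)(=O)C(F)(F)F
Why: Amine/silyl triflate enolisation of the acetyl group with trapping on oxygen is the standard O-silylation route to 2-siloxyvinyl diazoacetates, and the diazo ester tolerates it.

Step 6
Reactants: 5 7-methyl-6-vinyl-1,4-dioxaspiro[4.4]non-6-ene; 8 benzyl 2-diazo-3-(tert-butyldimethylsilyloxy)but-3-enoate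
Product: 10 bicyclic cycloheptadiene (benzyl ester on C4; C4=C5 TBS enol ether; C1=C2; C10 dioxolane; 7R), via cis-divinylcyclopropane 9 (not isolated)
Conditions: Rh2(S-PTAD)4 (1 mol %), hexanes, −20 °C → rt, slow addition of 8 (1.5 equiv); then PhMe, 80 °C
Reagents that add atoms: none
Why: The dirhodium carboxylate expels N2 from 8, and the rhodium-bound 2-siloxyvinyl carbene (donor/acceptor type) cyclopropanates the monosubstituted vinyl group of 5, forming C3–C4 and C2–C4 and giving the cis-divinylcyclopropane 9 with the ester trans to the cyclopentenyl group. 9 then undergoes a [3,3]-sigmatropic (Cope) shift through the boat transition state, which breaks C2–C4 and forms C6–C7, so the seven-membered ring closes by pericyclic ring expansion of the three-membered ring (overall a formal (4+3) cycloaddition) and not by a polar cyclisation. The closest known reaction type is the rhodium-catalysed tandem cyclopropanation/divinylcyclopropane rearrangement of siloxyvinyl diazoacetates with dienes, including 1-methyl-2-vinylcycloalkenes that deliver a quaternary methyl carbon. C7 is the only stereocentre left in 10, and its R configuration is relayed from the (1R,2S)-cyclopropane, fixed by the chiral catalyst, because the boat geometry lets only one face of the ring alkene reach C6. Site selectivity for the vinyl group over the tetrasubstituted ring alkene is steric, and the cis arrangement of the two alkenyl groups is the inherent diastereoselectivity of donor/acceptor carbenoids. The C7 methyl points inward in the boat and slows the rearrangement, hence the warming stage; the ketal avoids carbonyl-ylide formation and keeps the diene nucleophilic.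

Step 7
Reactants: 10 bicyclic cycloheptadiene
Product: 12 trans-fused 2α-alcohol (1α-H; C4=C5 TBS enol ether; C10 dioxolane), via C2-alkylborane 11 (not isolated)
Conditions: BH3·THF, THF, 0 °C → rt; then NaBO3·4H2O, THF/H2O, rt
Reagents that add atoms: sodium perborate, [Na+].[Na+].O[B-]1(O)OO[B-](O)(O)OO1; borane–tetrahydrofuran, B.C1CCOC1 (its boron is held only by 11)
Why: Hydroboration–oxidation places boron on the less substituted C2 and hydrogen on C1 in a syn fashion from the α face, anti to the pseudo-axial methyl on the neighbouring quaternary C7 (as Δ5-steroids and angularly methylated hydrindenes give trans-fused products), which sets C1 (H α, trans fusion) and C2 (O α, retention in the oxidation) together, while the tetrasubstituted push–pull enol ether, the benzyl ester and the ketal should not react.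

Step 8
Reactants: 12 trans-fused 2α-alcohol; 13 4-methoxybenzoyl chloride
Product: 14 2α-anisate (C4=C5 TBS enol ether; C10 dioxolane)
Conditions: Et3N, DMAP (cat.), CH2Cl2, 0 °C → rt
Reagents that add atoms: none
Why: DMAP-catalysed acyl transfer to the only free hydroxyl installs the ester of the target, which from here on also protects C2–OH.

Step 9
Reactants: 14 2α-anisate
Product: 15 C10 ketone (2α-anisate; C4=C5 TBS enol ether)
Conditions: PPTS, acetone/H2O (10:1), 50 °C
Reagents that add atoms: water, O
Why: Mild acid-catalysed hydrolysis (transketalisation) of the dioxolane, under which the TBS enol ether of the β-keto ester (comparable to an aryl silyl ether) and both esters should survive and neither β-elimination of the anisate nor epimerisation at C1 is expected.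

Step 10
Reactants: 15 C10 ketone
Product: 16 10β-hydroxy-10α-isopropyl carbinol (2α-anisate; C4=C5 TBS enol ether)
Conditions: iPrMgCl, CeCl3 (anhydrous), THF, −78 °C; AcOH quench at −78 °C
Reagents that add atoms: isopropylmagnesium chloride, CC(C)[Mg]Cl
Why: Organocerium 1,2-addition suppresses enolisation, β-elimination and reduction, and the reagent should attack the trans-fused cyclopentanone from the α face, anti to the 1,3-related axial C7 methyl (as nucleophiles do with 16- and 17-oxo steroids), giving the 10β-alcohol, while the ketone reacts far faster than the hindered electron-rich anisate or the vinylogous-carbonate benzyl ester.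

Step 11
Reactants: 16 10β-hydroxy-10α-isopropyl carbinol
Product: 17 C4-methyl β-keto benzyl ester (C5 ketone; C4 epimers)
Conditions: TBAF, MeI (excess), THF, −20 → 0 °C
Reagents that add atoms: iodomethane, CI
Why: Fluoride cleaves the enol silane and the tetrabutylammonium β-keto ester enolate is C-methylated by iodomethane in the same flask (fluoride-promoted alkylation of a silyl enol ether), making C4 quaternary; its configuration is irrelevant because the centre becomes sp2 in step 14.

Step 12
Reactants: 17 C4-methyl β-keto benzyl ester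
Product: 19 C6-hydroxy ketone (C4 and C6 epimers), via bis(trimethylsilyl) enol ether 18 (not isolated)
Conditions: TMSOTf, Et3N, CH2Cl2, 0 °C; then mCPBA, NaHCO3, CH2Cl2, −20 °C; then 1 M HCl, THF, 0 °C
Reagents that add atoms: 3-chloroperbenzoic acid, OOC(=O)c1cccc(Cl)c1; trimethylsilyl triflate, C[Si](C)(C)OS(=O)(=O)C(F)(F)F (its silyl groups are held only by 18)
Why: Rubottom oxidation: with C4 quaternary the ketone can enolise only toward C6, the silyl enol ether is epoxidised and rearranges to the α-silyloxy ketone, and acid removes both TMS groups; the C6 configuration (expected mainly α, anti to the C7 methyl) does not matter because C6 is re-oxidised in step 14, and no strong base touches the anisate or the tertiary alcohol.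

Step 13
Reactants: 19 C6-hydroxy ketone
Product: 21 4-methyl-6-hydroxy-5-ketone (C4 and C6 epimers), via β-keto acid 20 (not isolated)
Conditions: H2 (1 atm), 10% Pd/C, EtOAc, rt; filter; PhMe, 60 °C
Reagents that add atoms: none
Why: Hydrogenolysis of the benzyl ester followed by thermal decarboxylation of the β-keto acid through the cyclic six-membered transition state; there is no alkene in the molecule at this point and the aryl ester is not benzylic, so nothing else should be reduced.

Step 14
Reactants: 21 4-methyl-6-hydroxy-5-ketone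
Product: 23 ene-5,6-dione (C3=C4; 2α-anisate; 10β-OH), via saturated 5,6-dione 22 (not isolated)
Conditions: IBX (5 equiv), DMSO, rt then 75 °C
Reagents that add atoms: none
Why: IBX first oxidises the α-ketol to the 1,2-dione and then, on heating, dehydrogenates it through its enol (IBX dehydrogenation of carbonyl compounds); the dione can enolise only toward C4 and C7 has no hydrogen, so the new double bond can only be C3=C4.

Step 15
Reactants: 23 ene-5,6-dione
Product: 24 CNP0299970.1 (target)
Conditions: NaBH4, MeOH/CH2Cl2 (1:1), −78 °C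
Reagents that add atoms: none
Why: Sodium borohydride should reduce the non-conjugated C6 carbonyl in preference to the conjugated C5 carbonyl (the selectivity known from the Wieland–Miescher ketone and androst-4-ene-3,17-dione), with hydride entering anti to the adjacent axial C7 methyl (α face, as 17-oxo steroids give 17β-ols), which gives the 6β-alcohol cis to the methyl group.

**Compound list**

1 | 3-methylcyclopent-2-en-1-one | CC1=CC(=O)CC1 | starting material
2 | 2-iodo-3-methylcyclopent-2-en-1-one | CC1=C(I)C(=O)CC1 | intermediate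
3 | 6-iodo-7-methyl-1,4-dioxaspiro[4.4]non-6-ene | CC1=C(I)C2(CC1)OCCO2 | intermediate
4 | potassium vinyltrifluoroborate | C=C[B-](F)(F)F.[K+] | starting material
5 | 7-methyl-6-vinyl-1,4-dioxaspiro[4.4]non-6-ene | C=CC1=C(C)CCC12OCCO2 | intermediate
6 | benzyl acetoacetate | CC(=O)CC(=O)OCc1ccccc1 | starting material
7 | benzyl 2-diazo-3-oxobutanoate | CC(=O)C(=[N+]=[N-])C(=O)OCc1ccccc1 | intermediate
8 | benzyl 2-diazo-3-(tert-butyldimethylsilyloxy)but-3-enoate | C=C(O[Si](C)(C)C(C)(C)C)C(=[N+]=[N-])C(=O)OCc1ccccc1 | intermediate
9 | benzyl (1R,2S)-1-[1-(TBS-oxy)vinyl]-2-(7-methyl-1,4-dioxaspiro[4.4]non-6-en-6-yl)cyclopropane-1-carboxylate (cis-divinylcyclopropane) | C=C(O[Si](C)(C)C(C)(C)C)[C@@]1(C(=O)OCc4ccccc4)C[C@H]1C2=C(C)CCC23OCCO3 | intermediate (not isolated)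
10 | bicyclic cycloheptadiene: benzyl ester on C4, C4=C5 TBS enol ether, C1=C2, C10 dioxolane, (7R) quaternary methyl | O=C(OCc1ccccc1)C1=C(O[Si](C)(C)C(C)(C)C)C[C@@]2(C)CCC3(OCCO3)C2=CC1 | intermediate
11 | C2-alkylborane (2α-BH2, 1α-H) | B[C@H]1CC(C(=O)OCc2ccccc2)=C(O[Si](C)(C)C(C)(C)C)C[C@@]3(C)CCC4(OCCO4)[C@H]13 | intermediate (not isolated)
12 | trans-fused 2α-alcohol (1α-H, 7β-Me), C4=C5 TBS enol ether, C10 dioxolane | O[C@H]1CC(C(=O)OCc2ccccc2)=C(O[Si](C)(C)C(C)(C)C)C[C@@]3(C)CCC4(OCCO4)[C@H]13 | intermediate
13 | 4-methoxybenzoyl chloride | COc1ccc(C(Cl)=O)cc1 | starting material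
14 | 2α-anisate of 12 | COc1ccc(cc1)C(=O)O[C@H]2CC(C(=O)OCc3ccccc3)=C(O[Si](C)(C)C(C)(C)C)C[C@@]4(C)CCC5(OCCO5)[C@H]24 | intermediate
15 | C10 ketone (2α-anisate, C4=C5 TBS enol ether) | COc1ccc(cc1)C(=O)O[C@H]2CC(C(=O)OCc3ccccc3)=C(O[Si](C)(C)C(C)(C)C)C[C@@]4(C)CCC(=O)[C@H]24 | intermediate
16 | 10β-hydroxy-10α-isopropyl carbinol (2α-anisate, C4=C5 TBS enol ether) | COc1ccc(cc1)C(=O)O[C@H]2CC(C(=O)OCc3ccccc3)=C(O[Si](C)(C)C(C)(C)C)C[C@@]4(C)CC[C@@](O)(C(C)C)[C@H]24 | intermediate
17 | C4-methyl β-keto benzyl ester (C5 ketone; C4 epimers) | COc1ccc(cc1)C(=O)O[C@H]2CC(C)(C(=O)OCc3ccccc3)C(=O)C[C@@]4(C)CC[C@@](O)(C(C)C)[C@H]24 | intermediate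
18 | C5=C6 trimethylsilyl enol ether with C10–OTMS | COc1ccc(cc1)C(=O)O[C@H]2CC(C)(C(=O)OCc3ccccc3)C(O[Si](C)(C)C)=C[C@@]4(C)CC[C@@](O[Si](C)(C)C)(C(C)C)[C@H]24 | intermediate (not isolated)
19 | C6-hydroxy C5-ketone, C4 methyl and benzyl ester (C4, C6 epimers) | COc1ccc(cc1)C(=O)O[C@H]2CC(C)(C(=O)OCc3ccccc3)C(=O)C(O)[C@@]4(C)CC[C@@](O)(C(C)C)[C@H]24 | intermediate
20 | β-keto acid from 19 | COc1ccc(cc1)C(=O)O[C@H]2CC(C)(C(O)=O)C(=O)C(O)[C@@]3(C)CC[C@@](O)(C(C)C)[C@H]23 | intermediate (not isolated)
21 | 4-methyl-6-hydroxy-5-ketone (C4, C6 epimers) | COc1ccc(cc1)C(=O)O[C@H]2CC(C)C(=O)C(O)[C@@]3(C)CC[C@@](O)(C(C)C)[C@H]23 | intermediate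
22 | saturated 4-methyl-5,6-dione (enolised toward C4) | COc1ccc(cc1)C(=O)O[C@H]2CC(C)C(=O)C(=O)[C@@]3(C)CC[C@@](O)(C(C)C)[C@H]23 | intermediate (not isolated)
23 | ene-5,6-dione (C3=C4, 2α-anisate, 10β-OH, 10α-iPr) | COc1ccc(cc1)C(=O)O[C@H]2C=C(C)C(=O)C(=O)[C@@]3(C)CC[C@@](O)(C(C)C)[C@H]23 | intermediate
24 | CNP0299970.1: 1α-H, 2α-anisoyloxy, 6β-OH, 7β-Me, 10β-OH, 10α-iPr; (1S,2S,6R,7S,10R) | COc1ccc(C(=O)O[C@H]2C=C(C)C(=O)[C@H](O)[C@@]3(C)CC[C@@](O)(C(C)C)[C@H]23)cc1 | target

**Count and risks**

Total steps: 15. Longest linear sequence: 13 (steps 1–3 and 6–15, from 1).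

Step 10 (isopropyl addition). What may go wrong: base-induced β-elimination of the anisate toward the enone, attack of the organometallic on the aryl ester, acyl transfer to the new tertiary alkoxide, or enolisation in place of addition. The fallback sets out from 12 and returns at 16, with no ester on C2 during the organometallic step. The ketal of 12 is hydrolysed first (PPTS, wet acetone) to the β-hydroxy ketone F1. Excess isopropylcerium reagent (−78 °C) is then added to the chelated alkoxy ketone, again from the α face, to give the diol F2. The secondary C2 hydroxyl of F2 is acylated selectively with 13 (Et3N, DMAP, 0 °C; the tertiary carbinol should not react) to give 16.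

Step 14 (double oxidation with IBX). What may go wrong: the dehydrogenation stalls at the strongly enolised dione, or the enol is hydroxylated or over-oxidised. The fallback sets out from 17 and returns at 23, with the dehydrogenation done before C6 is oxidised. Hydrogenolysis of 17 (H2, Pd/C) gives the β-keto acid F3, which loses CO2 on warming to the α-methyl ketone F4. IBX (DMSO, 70 °C) dehydrogenates this simple ketone to the C3=C4 enone F5, again the only possible position. Riley oxidation of the C6 methylene of F5 (SeO2, pyridine, dioxane, 90 °C; C7 is quaternary, so no further dehydrogenation can compete) gives 23.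

Step 15 (reduction of the dione). What may go wrong: hydride attack at the conjugated carbonyl or at C3 (1,4-addition), or over-reduction. The fallback sets out from 23 and returns at 24 and needs no discrimination between the carbonyls. Luche reduction (NaBH4, CeCl3·7H2O, MeOH, −40 °C) takes both carbonyls to the 5,6-diol F6, with C6–OH β for the same steric reason and the C5 configuration immaterial. MnO2 (CH2Cl2, rt) then oxidises only the allylic C5 hydroxyl back to the enone, giving 24.

**Further compounds**

F1 | step 10 | β-hydroxy ketone: 2α-OH, C10 ketone, C4=C5 TBS enol ether | O[C@H]1CC(C(=O)OCc2ccccc2)=C(O[Si](C)(C)C(C)(C)C)C[C@@]3(C)CCC(=O)[C@H]13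
F2 | step 10 | diol: 2α-OH, 10β-OH, 10α-isopropyl, C4=C5 TBS enol ether | O[C@H]1CC(C(=O)OCc2ccccc2)=C(O[Si](C)(C)C(C)(C)C)C[C@@]3(C)CC[C@@](O)(C(C)C)[C@H]13
F3 | step 14 | β-keto acid from 17 (C6 methylene) | COc1ccc(cc1)C(=O)O[C@H]2CC(C)(C(O)=O)C(=O)C[C@@]3(C)CC[C@@](O)(C(C)C)[C@H]23
F4 | step 14 | 4-methyl-5-ketone (C6 methylene; C4 epimers) | COc1ccc(cc1)C(=O)O[C@H]2CC(C)C(=O)C[C@@]3(C)CC[C@@](O)(C(C)C)[C@H]23
F5 | step 14 | C3=C4 enone with C6 methylene | COc1ccc(cc1)C(=O)O[C@H]2C=C(C)C(=O)C[C@@]3(C)CC[C@@](O)(C(C)C)[C@H]23
F6 | step 15 | 5,6-diol (6β-OH; C5 epimers), C3=C4 | COc1ccc(cc1)C(=O)O[C@H]2C=C(C)C(O)[C@H](O)[C@@]3(C)CC[C@@](O)(C(C)C)[C@H]23
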